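**Strategy.** In eudesmane numbering, ring A (C1–C5, C10) is oxygenated at C1 and C4; this 1,4-relationship makes it the one-carbon homologue of a cyclopentane-1,3-dione. Ring B and four stereocentres (C5, C6, C9, C10) are therefore set first by an enantioselective Diels–Alder reaction of 4-methylcyclopent-4-ene-1,3-dione with a 1,4-bis(silyloxy)-2-isopropylbutadiene, which gives a cis-hydrindane-1,3-dione. In the key step a zinc carbenoid cyclopropanates its enolate and the donor–acceptor cyclopropane fragments, inserting CH2 next to the acidic CH2 and expanding the five-membered ring to the cyclohexane-1,4-dione ring A. Epimerisation at C5, C4 methylenation/dihydroxylation, redox inversion at C9, hydroxyl-directed hydrogenation at C7 and orthoester exchange complete the target.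

Key step: step 6

Remark on names: locants and α/β refer to the eudesmane skeleton in its usual drawing (ring A = C1–C5, C10; ring B = C5–C10; C14 = methyl on C10; C15 on C4; α below, β above the plane); the target has the 10-methyl α.

Which hand of the catalyst of step 5 gives the enantiomer drawn is settled by one calibration run.

Step 1
Reactants: 1 3-methylcyclopent-2-en-1-one
Product: 2 4-methylcyclopent-4-ene-1,3-dione
Conditions: t-BuOOH (70% in water, 5 equiv), Rh2(cap)4 (dirhodium tetracaprolactamate, 1 mol %), K2CO3, CH2Cl2, rt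
Reagents that add atoms: tert-butyl hydroperoxide, CC(C)(C)OO
Why: Dirhodium caprolactamate/t-BuOOH allylic oxidation of a cyclic enone converts its only ring CH2 that is allylic to the alkene (the γ-position) into a carbonyl, giving the ene-dione without creating a stereocentre.

Step 2
Reactants: 3 isobutyltriphenylphosphonium bromide; 4 ethyl formate
Product: 6 3-methyl-2-(triphenylphosphoranylidene)butanal, via isobutylidenetriphenylphosphorane 5 (not isolated)
Conditions: n-BuLi, THF, 0 °C; then HCO2Et, 0 °C to rt
Reagents that add atoms: none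
Why: Deprotonation gives the non-stabilised ylide, and its C-formylation by ethyl formate (acylation of a phosphorus ylide, the released ethoxide re-forming the ylide) delivers the stabilised formyl ylide.

Step 3
Reactants: 6 3-methyl-2-(triphenylphosphoranylidene)butanal; 7 (tert-butyldimethylsilyloxy)acetaldehyde
Product: 8 (E)-4-(tert-butyldimethylsilyloxy)-2-isopropylbut-2-enal
Conditions: toluene, 90 °C
Reagents that add atoms: none
Why: Wittig olefination of a reactive α-silyloxy aldehyde with a stabilised α-branched formyl ylide gives the trisubstituted enal with CHO trans to CH2OTBS, the usual E outcome for stabilised ylides.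

Step 4
Reactants: 8 (E)-4-(tert-butyldimethylsilyloxy)-2-isopropylbut-2-enal
Product: 9 (1E,3E)-4-(tert-butyldimethylsilyloxy)-2-isopropyl-1-(triisopropylsilyloxy)buta-1,3-diene
Conditions: i-Pr3SiOTf, Et3N, Et2O, −78 °C to rt
Reagents that add atoms: triisopropylsilyl trifluoromethanesulfonate, CC(C)[Si](OS(=O)(=O)C(F)(F)F)(C(C)C)C(C)C
Why: O-silylation of the enal and γ-deprotonation (vinylogous soft enolisation) give the 1-silyloxydiene, the s-trans enal fixing the 1E enol ether and allylic strain with the cis isopropyl group placing the OTBS group outside (3E).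

Step 5
Reactants: 2 4-methylcyclopent-4-ene-1,3-dione; 9 (1E,3E)-4-(tert-butyldimethylsilyloxy)-2-isopropyl-1-(triisopropylsilyloxy)buta-1,3-diene
Product: 10 endo adduct, a cis-hydrindane-1,3-dione (5α-H; 10α-methyl; 6β-OTIPS; 9β-OTBS; 7-ene)
Conditions: 1-(2-methylphenyl)-3,3-diphenyltetrahydro-1H,3H-pyrrolo[1,2-c][1,3,2]oxazaborole (20 mol %, enantiomer as required for 10), HN(SO2CF3)2 (20 mol %), CH2Cl2, −78 to −40 °C
Reagents that add atoms: none
Why: This is a catalytic enantioselective Diels–Alder reaction of a 2-ene-1,4-dione under chiral oxazaborolidinium activation, in which the catalyst binds the carbonyl next to the vinylic C5–H, the leading bond joins the less hindered OTBS terminus (C9) to the methyl-bearing C10 while the isopropyl-flanked OTIPS terminus (C6) closes onto C5, the endo transition state puts both silyloxy groups cis to the dione ring and trans to 5-H/10-methyl, and the catalyst shields one enantiotopic face, so that C5, C6, C9 and C10 are set at once.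

Step 6
Reactants: 10 endo adduct, a cis-hydrindane-1,3-dione
Product: 11 9β-(tert-butyldimethylsilyloxy)-6β-(triisopropylsilyloxy)-15-nor-5α,10α-eudesm-7-ene-1,4-dione (cis-fused)
Conditions: Et2Zn (4 equiv), CH2I2 (4 equiv), CH2Cl2, 0 °C to rt; then aqueous NH4Cl
Reagents that add atoms: diiodomethane, ICI
Why: Et2Zn deprotonates the enolised 1,3-dione and the carbenoid EtZnCH2I cyclopropanates the enolate C=C to a zinc cyclopropanolate whose ring-fusion bond, flanked by the alkoxide donor and the remaining carbonyl acceptor, fragments in a retro-aldol sense, so that the new CH2 ends up inside the ring and the five-membered dione becomes the cyclohexane-1,4-dione of ring A after protonation. The closest known reaction is the zinc-carbenoid (Zercher) chain extension of β-diketones and its ring-expanding version on cyclic β-keto esters, with the fluoride- or acid-induced opening of donor–acceptor siloxycyclopropanes as the stepwise relative. The only ring closed is the transient cyclopropane (concerted methylene transfer to the enolate), and the six-membered ring then arises by cleavage of the bond shared by the three- and five-membered rings, not by a cyclisation. No stereocentre is created, since the cyclopropane carbons revert to CH2 and C=O, and C5, C6, C9 and C10 are untouched. The step needs chemoselectivity for the enolate over the 7-ene, which the far higher nucleophilicity of the zinc enolate and the isopropyl and two bulky silyloxy groups around the alkene should secure; it needs no regioselectivity because insertion on either side of the central CH2 gives the same 1,4-dione, and a second insertion is not expected because the product enolate is no longer a β-dicarbonyl.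

Step 7
Reactants: 11 9β-(tert-butyldimethylsilyloxy)-6β-(triisopropylsilyloxy)-15-nor-5α,10α-eudesm-7-ene-1,4-dione
Product: 12 9β-(tert-butyldimethylsilyloxy)-6β-(triisopropylsilyloxy)-15-nor-5β,10α-eudesm-7-ene-1,4-dione (trans-fused)
Conditions: DBU (1,8-diazabicyclo[5.4.0]undec-7-ene, 0.2 equiv), CH2Cl2, 0 °C
Reagents that add atoms: none
Why: Base-mediated epimerisation through the C4/C5 enolate should convert the cis- into the trans-fused 10-methyldecalin-1,4-dione (as in classical isomerisations of quinone Diels–Alder adducts) and make the 6-silyloxy group equatorial, a catalytic amidine at low temperature being chosen so that reprotonation outpaces E1cB loss of the poor silanolate leaving group.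

Step 8
Reactants: 12 9β-(tert-butyldimethylsilyloxy)-6β-(triisopropylsilyloxy)-15-nor-5β,10α-eudesm-7-ene-1,4-dione
Product: 13 9β-(tert-butyldimethylsilyloxy)-6β-(triisopropylsilyloxy)-5β,10α-eudesma-4(15),7-dien-1-one
Conditions: Zn, CH2Br2, TiCl4 (preformed Lombardo reagent), THF/CH2Cl2, 0 °C to rt
Reagents that add atoms: dibromomethane, BrCBr
Why: Takai–Lombardo methylenation, a non-basic olefination for hindered epimerisable ketones, should react only at the C4 carbonyl because the C1 carbonyl is neopentylic and shielded on both faces by the axial 10α-methyl and the axial 9β-silyloxy group.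

Step 9
Reactants: 13 9β-(tert-butyldimethylsilyloxy)-6β-(triisopropylsilyloxy)-5β,10α-eudesma-4(15),7-dien-1-one
Product: 14 9β-(tert-butyldimethylsilyloxy)-4β,15-dihydroxy-6β-(triisopropylsilyloxy)-5β,10α-eudesm-7-en-1-one
Conditions: OsO4 (5 mol %), N-methylmorpholine N-oxide, acetone/H2O, rt
Reagents that add atoms: N-methylmorpholine N-oxide, C[N+]1([O-])CCOCC1; water, O
Why: Upjohn dihydroxylation should take place at the exocyclic 1,1-disubstituted alkene (the 7-ene is buried between isopropyl and two silyloxy groups) from the β face opposite the syn-axial 10α-methyl, giving the equatorial 4β-OH and the axial 15-CH2OH.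

Step 10
Reactants: 14 9β-(tert-butyldimethylsilyloxy)-4β,15-dihydroxy-6β-(triisopropylsilyloxy)-5β,10α-eudesm-7-en-1-one
Product: 15 4β,9β,15-trihydroxy-6β-(triisopropylsilyloxy)-5β,10α-eudesm-7-en-1-one
Conditions: HF·pyridine, pyridine, THF, 0 °C to rt
Reagents that add atoms: none
Why: Buffered HF·pyridine cleaves a tert-butyldimethylsilyl ether much faster than the bulkier triisopropylsilyl ether (selective desilylation), so only the 9-hydroxyl is unmasked.

Step 11
Reactants: 15 4β,9β,15-trihydroxy-6β-(triisopropylsilyloxy)-5β,10α-eudesm-7-en-1-one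
Product: 16 4β,15-dihydroxy-6β-(triisopropylsilyloxy)-5β,10α-eudesm-7-ene-1,9-dione
Conditions: MnO2, CH2Cl2, rt
Reagents that add atoms: none
Why: MnO2 oxidises only the allylic 9-alcohol to the enone and leaves the saturated primary and tertiary hydroxyls, which erases the wrong C9 configuration inherited from the endo cycloaddition.

Step 12
Reactants: 16 4β,15-dihydroxy-6β-(triisopropylsilyloxy)-5β,10α-eudesm-7-ene-1,9-dione
Product: 17 6β-(triisopropylsilyloxy)-5β,10α-eudesm-7-ene-1α,4β,9α,15-tetrol
Conditions: NaBH4, CeCl3·7H2O, MeOH, −78 to 0 °C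
Reagents that add atoms: none
Why: Luche 1,2-reduction should deliver hydride axially to both carbonyls from the β face anti to the adjacent axial 10α-methyl, giving the equatorial 1α- and 9α-alcohols, as in reductions of Wieland–Miescher-type ketones.

Step 13
Reactants: 17 6β-(triisopropylsilyloxy)-5β,10α-eudesm-7-ene-1α,4β,9α,15-tetrol
Product: 18 6β-(triisopropylsilyloxy)-5β,7αH,10α-eudesmane-1α,4β,9α,15-tetrol
Conditions: H2 (1 atm), [Ir(cod)(PCy3)(py)]PF6 (10 mol %), CH2Cl2, rt
Reagents that add atoms: none
Why: In this hydroxyl-directed hydrogenation the allylic 9α-OH binds iridium and delivers H2 to the α face of the 7-ene (the β face is also blocked by 6β-OTIPS), which sets C7 with the isopropyl group β, axial and cis to O6.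

Step 14
Reactants: 18 6β-(triisopropylsilyloxy)-5β,7αH,10α-eudesmane-1α,4β,9α,15-tetrol
Product: 19 5β,7αH,10α-eudesmane-1α,4β,6β,9α,15-pentol
Conditions: Bu4NF, THF, 50 °C
Reagents that add atoms: none
Why: Fluoride cleaves the remaining silyl ether and frees the 6β-hydroxyl without touching any stereocentre.

Step 15
Reactants: 20 (E)-β-bromostyrene; 21 tetramethyl orthocarbonate
Product: 23 trimethyl orthocinnamate, via (E)-styrylmagnesium bromide 22 (not isolated)
Conditions: Mg, THF, rt; then C(OMe)4 (3 equiv), 60 °C
Reagents that add atoms: none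
Why: The alkenyl Grignard reagent forms with retention of the E geometry and displaces one methoxide of the orthocarbonate (Tschitschibabin orthoester synthesis), excess orthocarbonate suppressing a second addition.

Step 16
Reactants: 19 5β,7αH,10α-eudesmane-1α,4β,6β,9α,15-pentol; 23 trimethyl orthocinnamate
Product: 24 CNP0252898.2, the 4β,6β,15-orthocinnamate of 5β,7αH,10α-eudesmane-1α,4β,6β,9α,15-pentol
Conditions: 23 (1.1 equiv), camphorsulfonic acid (10 mol %), 4 Å molecular sieves, CH2Cl2, rt; Et3N quench
Reagents that add atoms: none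
Why: Acid-catalysed transorthoesterification is reversible and should funnel to the caged 2,7,8-trioxabicyclo[3.2.1]octane that spans the primary 15-OH, the tertiary 4β-OH and the peri 6β-OH (analogy: selective 1,3,5-orthoester formation of myo-inositol), while the 1α,9α-diol cannot form a cage and stays free and the configuration of the orthoester carbon is dictated by the cage.

**Compound list**

1 | 3-methylcyclopent-2-en-1-one | CC1=CC(=O)CC1 | starting material
2 | 4-methylcyclopent-4-ene-1,3-dione | CC1=CC(=O)CC1=O | intermediate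
3 | isobutyltriphenylphosphonium bromide | CC(C)C[P+](c1ccccc1)(c1ccccc1)c1ccccc1.[Br-] | starting material
4 | ethyl formate | CCOC=O | starting material
5 | isobutylidenetriphenylphosphorane | CC(C)C=P(c1ccccc1)(c1ccccc1)c1ccccc1 | intermediate (not isolated)
6 | 3-methyl-2-(triphenylphosphoranylidene)butanal | CC(C)C(C=O)=P(c1ccccc1)(c1ccccc1)c1ccccc1 | intermediate
7 | (tert-butyldimethylsilyloxy)acetaldehyde | O=CCO[Si](C)(C)C(C)(C)C | starting material
8 | (E)-4-(tert-butyldimethylsilyloxy)-2-isopropylbut-2-enal | O=C/C(C(C)C)=C/CO[Si](C)(C)C(C)(C)C | intermediate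
9 | (1E,3E)-4-(tert-butyldimethylsilyloxy)-2-isopropyl-1-(triisopropylsilyloxy)buta-1,3-diene | CC(C)[Si](C(C)C)(C(C)C)O/C=C(C(C)C)/C=C/O[Si](C)(C)C(C)(C)C | intermediate
10 | endo adduct: 7-(tert-butyldimethylsilyloxy)-5-isopropyl-7a-methyl-4-(triisopropylsilyloxy)-3a,4,7,7a-tetrahydro-1H-indene-1,3(2H)-dione, cis-fused, both silyloxy groups trans to 3a-H and 7a-methyl (eudesmane labels 5α-H, 10α-Me, 6β-OTIPS, 9β-OTBS; largely enolised) | O=C1CC(=O)[C@@]2(C)[C@@H](O[Si](C)(C)C(C)(C)C)C=C(C(C)C)[C@@H](O[Si](C(C)C)(C(C)C)C(C)C)[C@@H]12 | intermediate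
11 | 9β-(tert-butyldimethylsilyloxy)-6β-(triisopropylsilyloxy)-15-nor-5α,10α-eudesm-7-ene-1,4-dione (cis-fused) | O=C1CCC(=O)[C@@]2(C)[C@@H](O[Si](C)(C)C(C)(C)C)C=C(C(C)C)[C@@H](O[Si](C(C)C)(C(C)C)C(C)C)[C@@H]12 | intermediate
12 | 9β-(tert-butyldimethylsilyloxy)-6β-(triisopropylsilyloxy)-15-nor-5β,10α-eudesm-7-ene-1,4-dione (trans-fused) | O=C1CCC(=O)[C@@]2(C)[C@@H](O[Si](C)(C)C(C)(C)C)C=C(C(C)C)[C@@H](O[Si](C(C)C)(C(C)C)C(C)C)[C@H]12 | intermediate
13 | 9β-(tert-butyldimethylsilyloxy)-6β-(triisopropylsilyloxy)-5β,10α-eudesma-4(15),7-dien-1-one | C=C1CCC(=O)[C@@]2(C)[C@@H](O[Si](C)(C)C(C)(C)C)C=C(C(C)C)[C@@H](O[Si](C(C)C)(C(C)C)C(C)C)[C@H]12 | intermediate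
14 | 9β-(tert-butyldimethylsilyloxy)-4β,15-dihydroxy-6β-(triisopropylsilyloxy)-5β,10α-eudesm-7-en-1-one | OC[C@]1(O)CCC(=O)[C@@]2(C)[C@@H](O[Si](C)(C)C(C)(C)C)C=C(C(C)C)[C@@H](O[Si](C(C)C)(C(C)C)C(C)C)[C@H]12 | intermediate
15 | 4β,9β,15-trihydroxy-6β-(triisopropylsilyloxy)-5β,10α-eudesm-7-en-1-one | OC[C@]1(O)CCC(=O)[C@@]2(C)[C@@H](O)C=C(C(C)C)[C@@H](O[Si](C(C)C)(C(C)C)C(C)C)[C@H]12 | intermediate
16 | 4β,15-dihydroxy-6β-(triisopropylsilyloxy)-5β,10α-eudesm-7-ene-1,9-dione | OC[C@]1(O)CCC(=O)[C@@]2(C)C(=O)C=C(C(C)C)[C@@H](O[Si](C(C)C)(C(C)C)C(C)C)[C@H]12 | intermediate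
17 | 6β-(triisopropylsilyloxy)-5β,10α-eudesm-7-ene-1α,4β,9α,15-tetrol | OC[C@]1(O)CC[C@H](O)[C@@]2(C)[C@H](O)C=C(C(C)C)[C@@H](O[Si](C(C)C)(C(C)C)C(C)C)[C@H]12 | intermediate
18 | 6β-(triisopropylsilyloxy)-5β,7αH,10α-eudesmane-1α,4β,9α,15-tetrol | OC[C@]1(O)CC[C@H](O)[C@@]2(C)[C@H](O)C[C@@H](C(C)C)[C@@H](O[Si](C(C)C)(C(C)C)C(C)C)[C@H]12 | intermediate
19 | 5β,7αH,10α-eudesmane-1α,4β,6β,9α,15-pentol | OC[C@]1(O)CC[C@H](O)[C@@]2(C)[C@H](O)C[C@@H](C(C)C)[C@@H](O)[C@H]12 | intermediate
20 | (E)-β-bromostyrene | Br/C=C/c1ccccc1 | starting material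
21 | tetramethyl orthocarbonate | COC(OC)(OC)OC | starting material
22 | (E)-styrylmagnesium bromide | Br[Mg]/C=C/c1ccccc1 | intermediate (not isolated)
23 | trimethyl orthocinnamate, (E)-(3,3,3-trimethoxyprop-1-enyl)benzene | COC(OC)(OC)/C=C/c1ccccc1 | intermediate
24 | CNP0252898.2: 1α,9α-dihydroxy-5β,7αH,10α-eudesmane-4β,6β,15-triyl orthocinnamate | CC(C)[C@@H]1C[C@@H](O)[C@@]2(C)[C@@H]3[C@@H]1O[C@]1(/C=C/c4ccccc4)OC[C@@]3(CC[C@@H]2O)O1 | target

**Step count.** 16 steps in total; the longest linear sequence is 14 steps (steps 2–14 and 16); steps 1 and 15 are one-step side branches.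

**The three steps most likely to fail**

1. Step 6 (ring expansion). The zinc enolate of a cyclic 1,3-dione cannot chelate zinc, so methylene transfer may be slow; cyclopropanation of the 7-ene or methylation of the product enolate may then compete. The fallback sets out from 10 and isolates the donor–acceptor cyclopropane with a rhodium carbene instead of the zinc carbenoid. Silylation (Me3SiCl, Et3N) should give the trimethylsilyl enol ether F1. Cyclopropanation with allyl diazoacetate and Rh2(OAc)4 should give the siloxycyclopropane allyl ester F2. Et3N·3HF should open it by desilylation and retro-aldol cleavage to the ring-expanded β-keto allyl ester F3. Pd(PPh3)4 with morpholine should then remove the allyl ester with decarboxylation and return to 11.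

2. Step 5 (enantioselective Diels–Alder). The catalyst may discriminate poorly between the two faces or the two orientations of the diene, and the acidic catalyst may degrade the bis(silyl enol ether) diene before cycloaddition. The fallback sets out from 2 and 9 and uses no chiral catalyst. Thermal cycloaddition (toluene, rt), in which steric pairing alone should direct the regiochemistry, gives the racemic endo adduct F4. Its acidic enol is resolved by crystallisation of the 1-phenylethylammonium salt F5, using the amine enantiomer that crystallises with 10, and cold dilute HCl returns 10.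

3. Step 7 (C5 epimerisation). The C5 enolate may lose the 6-silyloxy group by E1cB elimination, or the cis/trans equilibrium may be less one-sided than expected because of the peri interaction between the 6-silyloxy group and the C4 carbonyl. The fallback sets out from 11 and uses the elimination instead of avoiding it. DBU in warm toluene drives it to the 5,7-dien-4-one F6. Copper-catalysed conjugate borylation (CuCl, NaOt-Bu, 4,5-bis(diphenylphosphino)-9,9-dimethylxanthene, B2pin2, MeOH) should add boron to C6 from the β face opposite the syn-axial 10α-methyl, and protonation at C5 should give the trans-fused β-boryl ketone F7. NaBO3 oxidation with retention gives the 6β-hydroxy ketone F8, and i-Pr3SiOTf/2,6-lutidine returns to 12.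

Further compounds
F1 | step 6 | trimethylsilyl enol ether of 10 (silyloxy on the carbonyl next to C5) | C[Si](C)(C)OC1=CC(=O)[C@@]2(C)[C@@H](O[Si](C)(C)C(C)(C)C)C=C(C(C)C)[C@@H](O[Si](C(C)C)(C(C)C)C(C)C)[C@@H]12
F2 | step 6 | siloxycyclopropane allyl ester from F1 (configuration of the three cyclopropane carbons immaterial) | C[Si](C)(C)OC12C(C(=O)OCC=C)C1C(=O)[C@@]3(C)[C@@H](O[Si](C)(C)C(C)(C)C)C=C(C(C)C)[C@@H](O[Si](C(C)C)(C(C)C)C(C)C)[C@@H]23
F3 | step 6 | allyl ester of the ring-expanded β-keto acid (ester on C3 of 11, epimer mixture at C3) | C=CCOC(=O)C1CC(=O)[C@@]2(C)[C@@H](O[Si](C)(C)C(C)(C)C)C=C(C(C)C)[C@@H](O[Si](C(C)C)(C(C)C)C(C)C)[C@H]2C1=O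
F4 | step 5 | racemic 10 (equimolar 10 and its enantiomer) | O=C1CC(=O)[C@@]2(C)[C@@H](O[Si](C)(C)C(C)(C)C)C=C(C(C)C)[C@@H](O[Si](C(C)C)(C(C)C)C(C)C)[C@@H]12.O=C1CC(=O)[C@]2(C)[C@H](O[Si](C)(C)C(C)(C)C)C=C(C(C)C)[C@H](O[Si](C(C)C)(C(C)C)C(C)C)[C@H]12
F5 | step 5 | 1-phenylethylammonium enolate of 10 (enantiopure amine, its stereocentre left unspecified in the SMILES) | CC([NH3+])c1ccccc1.[O-]C1=CC(=O)[C@@]2(C)[C@@H](O[Si](C)(C)C(C)(C)C)C=C(C(C)C)[C@@H](O[Si](C(C)C)(C(C)C)C(C)C)[C@@H]12
F6 | step 7 | 9β-(tert-butyldimethylsilyloxy)-15-nor-10α-eudesma-5,7-diene-1,4-dione | O=C1CCC(=O)[C@@]2(C)[C@@H](O[Si](C)(C)C(C)(C)C)C=C(C(C)C)C=C12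
F7 | step 7 | 9β-(tert-butyldimethylsilyloxy)-6β-(pinacolatoboryl)-15-nor-5β,10α-eudesm-7-ene-1,4-dione | O=C1CCC(=O)[C@@]2(C)[C@@H](O[Si](C)(C)C(C)(C)C)C=C(C(C)C)[C@@H](B3OC(C)(C)C(C)(C)O3)[C@H]12
F8 | step 7 | 9β-(tert-butyldimethylsilyloxy)-6β-hydroxy-15-nor-5β,10α-eudesm-7-ene-1,4-dione | O=C1CCC(=O)[C@@]2(C)[C@@H](O[Si](C)(C)C(C)(C)C)C=C(C(C)C)[C@@H](O)[C@H]12
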